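**Plan**

- Numbering: C1 is the ring alkene carbon carrying C7H2OBz, C2 the alkene CH, C3–C6 the carbinol carbons in sequence (3‑OH, 4‑OH, 5‑OBz, 6‑OH); the benzyl ring of the arene precursor carries the same numbers.
- Enabling feature: the six ring carbons plus C7 are the skeleton of benzyl benzoate, with the cis O4/O5 pair para and meta to C1 and O3/O6 on the two carbons flanking that pair. A para cycloaddition of an arenophile across C3/C6 followed by oxidation of the free C4=C5 bond writes exactly this pattern.
- Cuts, in retrosynthetic order: O5–benzoyl (through an O4/O5 orthobenzoate); C3–O and C6–O (singlet oxygen on the C6=C1–C2=C3 diene); O7–benzoyl; then C4–O, C5–O and the two C–N bonds of a urazole bridge, back to benzyl benzoate and MTAD.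
- Forward: the carbocycle is the arene itself. The only ring built is the diazabicyclo[2.2.2]octadiene, which is osmylated in the same pot, ketalised and dismantled by N2 loss to the diene; an endoperoxide is then formed and opened, and the esters are placed last.
- Stereochemistry: C4/C5 (absolute) come from osmylation of one enantiomer of the racemic cycloadduct by an OsO4·cinchona ligand complex; C3/C6 come from singlet oxygen adding anti to the acetonide; O5 over O4 comes from axial‑ester opening of the orthobenzoate.

Key step: step 1

Drawing convention: the ring is drawn with C1→C6 running counterclockwise; "up" is toward the viewer. CIP descriptors use the ring numbering above.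

The cinchona ligand is defined as the pseudoenantiomer that selects the cycloadduct enantiomer drawn as 3 (substituted flank in the open quadrant of the face‑selection model); the first run settles the choice.

**Route**

Step 1
Reactants: 1 benzyl benzoate; 2 4-methyl-1,2,4-triazoline-3,5-dione (MTAD)
Product: 5 urazole-bridged bicyclo[2.2.2]octene cis-4,5-diol, via arenophile cycloadduct 3 (not isolated), via osmate ester 4 (not isolated)
Conditions: 1 (3 equiv), 2 (1.0 equiv, limiting), CH2Cl2, white LEDs, −78 °C until the colour of 2 has faded; then OsO4 (0.45 equiv)/(DHQD)2PHAL or (DHQ)2PHAL (0.50 equiv, the pseudoenantiomer that furnishes 5) premixed in CH2Cl2, −78 °C; then Na2SO3, THF/H2O, −78 °C to rt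
Reagents that add atoms: OsO4, O=[Os](=O)(=O)=O
Why: Proposed new method: Visible-light-excited 2 forms an exciplex with the more electron-rich benzyl ring of 1 and collapses by a para [4+2] cycloaddition across C3/C6, so the one new ring (the N–N-bridged six-membered ring of a 2,3-diazabicyclo[2.2.2]octadiene) closes intermolecularly with both C–N bonds on one arene face and with C1 kept vinylic; the closest known chemistry is the racemic one-pot arenophile cycloaddition/OsO4 dihydroxylation of monosubstituted benzenes, here combined with stoichiometric cinchona-ligand osmylation (Sharpless-type asymmetric dihydroxylation in its first-cycle form, workable at −78 °C) used as a kinetic resolution of racemic 3. The bridgeheads C3/C6 are tied cis by the bridge, and O4 and O5 arrive cis through the concerted [3+2] addition of ligated OsO4 and anti to the urazole because its carbonyl groups screen the other face of C4=C5. Absolute configuration rests on the ligand: its OsO4 complex should consume faster the enantiomer of 3 that presents this anti face while placing its C6–C1 flank, with the benzoate arm available for aryl stacking in the ligand cleft, in the unhindered quadrant of the binding model, and 0.45 equiv of oxidant stops conversion short of the slower enantiomer. Site selectivity needs no help beyond the substrate, since cycloaddition avoids the electron-poor benzoyl ring and the ipso carbon and osmium prefers the disubstituted C4=C5 over the trisubstituted C1=C2. Keeping 2 as the limiting reagent means no free arenophile is present when the amine ligand is added. On warming with sulfite, 4 should be cleaved to 5 while the unreacted mirror image of 3 cycloreverts to 1 (recovered and resubmitted) and 2 (reduced to 4-methylurazole, which can be reoxidised to 2); recrystallisation of 5 is planned to raise its enantiomeric purity.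

Step 2
Reactants: 5 urazole-bridged bicyclo[2.2.2]octene cis-4,5-diol; 6 2,2-dimethoxypropane
Product: 7 4,5-O-isopropylidene urazole bicycle
Conditions: TsOH·H2O (cat.), acetone/CH2Cl2, rt
Reagents that add atoms: none
Why: Acid-catalysed transketalisation (acetonide formation) is expected to engage the cis-4,5-diol cleanly, masking it for the basic and oxidative steps ahead without touching any stereocentre.

Step 3
Reactants: 7 4,5-O-isopropylidene urazole bicycle
Product: 10 dienol acetonide, via bicyclic hydrazine 8 (not isolated), via bicyclic diazene 9 (not isolated)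
Conditions: KOH, i-PrOH, 85 °C; then AcOH to pH 6, CuCl2, H2O, 0 °C; then aq NH3, 0 °C
Reagents that add atoms: none
Why: Hydroxide hydrolysis of the urazole (which also saponifies the O7 benzoate) should give hydrazine 8, CuCl2 oxidises it to diazene 9, and this loses N2 at once by retro-Diels–Alder reaction to the C6=C1–C2=C3 diene, the standard unmasking of arenophile adducts, which deletes the C3/C6 bridgehead centres and leaves C4/C5 untouched.

Step 4
Reactants: 10 dienol acetonide; 11 benzoyl chloride
Product: 12 dienyl benzoate acetonide
Conditions: Et3N, 4-(dimethylamino)pyridine (cat.), CH2Cl2, 0 °C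
Reagents that add atoms: none
Why: Nucleophile-catalysed acylation of the only hydroxyl group restores the O7 benzoate that the hydrolysis removed.

Step 5
Reactants: 12 dienyl benzoate acetonide
Product: 14 3,6-enediol acetonide, via endoperoxide 13 (not isolated)
Conditions: O2, 5,10,15,20-tetraphenylporphyrin (cat.), white light, CH2Cl2, −40 °C; then thiourea, MeOH, 0 °C to rt
Reagents that add atoms: dioxygen, O=O
Why: Singlet-oxygen [4+2] cycloaddition joins C3 and C6 through an O–O bridge on the face opposite the cis-fused acetonide, and thiourea then reduces only the O–O bond, so 3-OH and 6-OH arise cis to each other and trans to O4/O5 under substrate control.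

Step 6
Reactants: 14 3,6-enediol acetonide
Product: 15 tetrol 7-benzoate
Conditions: AcOH/H2O (4:1), 50 °C
Reagents that add atoms: none
Why: Acid-catalysed acetal hydrolysis should free the 4,5-diol while the benzoate and the allylic alcohols, deactivated toward ionisation by their oxygenated neighbours, survive.

Step 7
Reactants: 15 tetrol 7-benzoate; 16 trimethyl orthobenzoate
Product: 18 target compound CNP0198957.1, via cyclic orthobenzoate 17 (not isolated)
Conditions: camphor-10-sulfonic acid (cat.), MeCN, rt; then AcOH/H2O (4:1), rt
Reagents that add atoms: water, O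
Why: Orthoester exchange is expected at the only cis-vicinal diol (O4/O5), and acid hydrolysis of the cyclic orthobenzoate opens through the hemiorthoester to the axial ester, which is O5 in the half-chair that keeps 6-OH pseudoaxial to avoid allylic 1,2-strain against C7 (orthoester-mediated regioselective monoacylation).

**Compound list**

1 | benzyl benzoate | O=C(OCc1ccccc1)c1ccccc1 | starting material
2 | 4-methyl-1,2,4-triazoline-3,5-dione (MTAD) | CN1C(=O)N=NC1=O | starting material
3 | arenophile cycloadduct: N-methylurazole bridging C3 and C6 of the benzyl ring of 1 (both N down), C1=C2 (C7H2OBz on C1) and C4=C5 remaining as alkenes; the (3S,6R) enantiomer shown is the one osmylated and forms together with its mirror image | O=C(OCC1=C[C@@H]2C=C[C@H]1N1N2C(=O)N(C)C1=O)c1ccccc1 | intermediate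
4 | osmate ester: cyclic O4,O5-glycolate of 3 with hexavalent osmium, O2Os(OR)2 carrying the cinchona ligand on osmium (ligand not drawn); O4/O5 up, N3/N6 down | O=C(OCC1=C[C@@H]2[C@@H]3O[Os](=O)(=O)O[C@@H]3[C@H]1N1N2C(=O)N(C)C1=O)c1ccccc1 | intermediate
5 | (3R,4S,5R,6S) urazole-bridged bicyclo[2.2.2]octene cis-4,5-diol: 4-OH and 5-OH up (anti to the urazole), N3/N6 down, C1=C2 with C7H2OBz on C1 | O=C(OCC1=C[C@@H]2[C@H](O)[C@H](O)[C@H]1N1N2C(=O)N(C)C1=O)c1ccccc1 | intermediate
6 | 2,2-dimethoxypropane | COC(C)(C)OC | starting material
7 | (3R,4S,5R,6S) 4,5-O-isopropylidene derivative of 5 (acetonide up, urazole down) | O=C(OCC1=C[C@@H]2[C@@H]3OC(C)(C)O[C@@H]3[C@H]1N1N2C(=O)N(C)C1=O)c1ccccc1 | intermediate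
8 | bicyclic hydrazine: 2,3-diazabicyclo[2.2.2]oct-5-ene with HN–NH bridging C3/C6 (down), 4,5-acetonide (up), C7H2OH on C1 | OCC1=C[C@@H]2[C@@H]3OC(C)(C)O[C@@H]3[C@H]1NN2 | intermediate
9 | bicyclic diazene: N=N analogue of 8 | OCC1=C[C@@H]2[C@@H]3OC(C)(C)O[C@@H]3[C@H]1N=N2 | intermediate
10 | dienol acetonide: (4S,5R) cyclohexadiene with C6=C1–C2=C3, C7H2OH on C1, cis-4,5-O-isopropylidene (up); [(3aR,7aS)-2,2-dimethyl-3a,7a-dihydro-1,3-benzodioxol-5-yl]methanol | OCC1=C[C@H]2OC(C)(C)O[C@H]2C=C1 | intermediate
11 | benzoyl chloride | O=C(Cl)c1ccccc1 | starting material
12 | dienyl benzoate acetonide: O7-benzoate of 10, (4S,5R) | O=C(OCC1=C[C@H]2OC(C)(C)O[C@H]2C=C1)c1ccccc1 | intermediate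
13 | endoperoxide: 2,3-dioxabicyclo[2.2.2]oct-5-ene with O–O bridging C3/C6 (down), 4,5-acetonide (up), C1=C2 with C7H2OBz | O=C(OCC1=C[C@@H]2[C@@H]3OC(C)(C)O[C@@H]3[C@H]1OO2)c1ccccc1 | intermediate
14 | (3R,4S,5R,6S) 3,6-enediol acetonide: cyclohex-1-ene with 3-OH down, 4,5-O-isopropylidene up, 6-OH down, C7H2OBz on C1 | O=C(OCC1=C[C@@H](O)[C@@H]2OC(C)(C)O[C@@H]2[C@H]1O)c1ccccc1 | intermediate
15 | tetrol 7-benzoate: [(3R,4S,5R,6S)-3,4,5,6-tetrahydroxycyclohex-1-en-1-yl]methyl benzoate (3-OH down, 4-OH up, 5-OH up, 6-OH down) | O=C(OCC1=C[C@@H](O)[C@H](O)[C@H](O)[C@H]1O)c1ccccc1 | intermediate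
16 | trimethyl orthobenzoate | COC(OC)(OC)c1ccccc1 | starting material
17 | cyclic orthobenzoate: 2-methoxy-2-phenyl-1,3-dioxolane spanning O4/O5 of 15 (up), both epimers at the orthoester carbon | O=C(OCC1=C[C@@H](O)[C@@H]2OC(OC)(c3ccccc3)O[C@@H]2[C@H]1O)c1ccccc1 | intermediate
18 | CNP0198957.1: [(3R,4S,5R,6S)-5-(benzoyloxy)-3,4,6-trihydroxycyclohex-1-en-1-yl]methyl benzoate (3-OH down, 4-OH up, 5-OBz up, 6-OH down) | O=C(OCC1=C[C@@H](O)[C@H](O)[C@H](OC(=O)c2ccccc2)[C@H]1O)c1ccccc1 | target

**Totals and risks**

Total step count: 7. Longest linear sequence: 7 steps (from 1 and 2).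

Steps most likely to fail:

1. Step 1 (proposed new method). The ligated osmium may discriminate poorly between the two cycloadduct enantiomers, giving 5 of low enantiomeric purity, and arenophile set free on warming may consume ligand. Fallback with known chemistry, setting out from 1 and 2 and returning at 5: the established racemic one-pot sequence (2 limiting, visible light, CH2Cl2, −78 °C; then OsO4 5 mol %, N-methylmorpholine N-oxide, acetone/H2O, −50 °C) should give 5 as a racemate with its mirror image, the enantiomeric urazole diol F1. The two are separated by preparative chromatography on a chiral stationary phase (supercritical CO2/MeOH, amylose carbamate column), and 5 re-enters at step 2.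

2. Step 7. The orthobenzoate may open toward the O4 ester, or the benzoyl group may migrate among O4, O5 and O6 during hydrolysis. Fallback setting out from 15 and returning at 18: benzoylation with 11 under catalysis by Ph2BOCH2CH2NH2 (diphenylborinic acid 2-aminoethyl ester) with i-Pr2NEt in MeCN. This activates the cis-diol as a borinate and acylates its equatorial oxygen, the opposite regiochemical rule to the orthoester opening. If the ring conformation turns out to place O4 axial, so that the orthoester delivers the wrong ester, O5 is then the equatorial oxygen favoured here. No new isolable compound arises.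

3. Step 3. Once released, the diene may be lost by Diels–Alder dimerisation or acid-promoted aromatisation during concentration and acylation. Fallback setting out from 10 (as the cold crude extract) and returning at 14: the solution is neither concentrated nor acylated but photooxygenated at once (O2, 5,10,15,20-tetraphenylporphyrin, light, CH2Cl2, −40 °C) to the endoperoxide alcohol F2. Thiourea in MeOH reduces this to the triol acetonide F3, a stable compound. Its primary hydroxyl alone is then benzoylated with 11 (1.05 equiv, 2,4,6-collidine, CH2Cl2, −40 °C) to give 14, so steps 4 and 5 are taken in reverse order.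

Further compounds
F1 | step 1 | mirror image of 5, (3S,4R,5S,6R) urazole-bridged cis-4,5-diol | O=C(OCC1=C[C@H]2[C@@H](O)[C@@H](O)[C@@H]1N1N2C(=O)N(C)C1=O)c1ccccc1
F0 | step 7 | none | none
F2 | step 3 | endoperoxide alcohol: O–O bridging C3/C6 (down), 4,5-acetonide (up), C7H2OH on C1 | OCC1=C[C@@H]2[C@@H]3OC(C)(C)O[C@@H]3[C@H]1OO2
F3 | step 3 | triol acetonide: 3-OH and 6-OH down, 4,5-O-isopropylidene up, C7H2OH on C1 | OCC1=C[C@@H](O)[C@@H]2OC(C)(C)O[C@@H]2[C@H]1O
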